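**Remark on the chemistry (assumption).** Which antipode of the chiral diamine steers the ring closure of step 10 towards the (R)-alcohol cannot be deduced with confidence for this aryl/benzyl pair, so it is assumed that one antipode does and that one is used. Structure check: diol 15, alcohol 16 and the target are stereochemically consistent. The sequence R (16) → S (17) → R (18) is a change of CIP priorities only, with the same arrangement in space at C3, so no structure needed correcting.

## Structural features

The target is a (3R)-isoflavan: benzene ring A is fused to the dihydropyran ring C (O1, C2, C3, C4), and ring B sits on C3. Ring B is fused through C2'–C3' to a 2,2-dimethyl-2H-pyran (ring D), so the C3 substituent is a 5-hydroxy-2,2-dimethyl-2H-chromen-8-yl group. Ring A is a fully differentiated phloroglucinol: O1 on C8a, a methyl ether on C5, a free phenol on C7 and a formyl group on C8 hydrogen-bonded to the 7-OH; only C6 carries hydrogen. C3 is the only stereocentre. It is tertiary, benzylic to ring B and flanked by two methylene groups, so no neighbouring centre can relay configuration. The fragile parts are ring D (a tertiary allylic aryl ether with a cis-styrenic alkene, which rules out hydrogenation and prolonged strong acid), the aldehyde, the two phenols and the electron-rich rings. The real difficulty is the absolute configuration at a carbon whose substituents (H, CH2O, CH2Ar, aryl) offer little bias. Behind it stand the regiochemical questions on ring A (C8 against C6, O7 against O5) and ring B (O2' against O4'). The chosen key step uses the fact that C3 lies between C2 and C4: with a second CH2OH in place of the C3 hydrogen, C3 is the prochiral carbon of a 1,3-diol, and forming O1–C8a from either oxygen closes ring C and creates the stereocentre in one event.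

## Logic of the disconnections

**22 ⇒ 20.** The O7–H and O4'–H bonds are traced back to O7–CH3 and O4'–CH2OCH3. Both phenols are unveiled last because a free 7-OH/8-CHO pair and a free ring B phenol would interfere with the base, hydride and metal chemistry before. The gain is that a symmetrical 5,7-dimethoxy ring A can be carried through the whole route. The forward step must tell 7-OMe from 5-OMe, which the neighbouring 8-CHO does by chelation, and must spare ring D.

**20 ⇒ 18.** The C8–CHO bond is cut. A formyl group cannot pass through LiAlH4 and would compete in the decarbonylation, so it is introduced after both. This leaves ring A unsubstituted at C8 for all earlier steps. The forward step must attack C8 in preference to C6 and to ring B.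

**18 ⇒ 17 ⇒ 16.** The C3–H bond is replaced retrosynthetically by C3–CHO and then C3–CH2OH. This turns the hard tertiary centre into a quaternary carbinol that can come from a prochiral diol. The forward steps must oxidise without touching ring D and must remove CO with retention at C3.

**16 ⇒ 15 (key disconnection).** The O1–C8a bond is cut. This removes ring C and the only stereocentre at once, since 15 is achiral. The forward step must choose one of two enantiotopic hydroxymethyl groups under catalyst control. The design of 15 is kept as it stands: both methoxy groups are meta to C8a, C8 is free, every phenol is capped and nothing in it is labile to carbonate.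

**15 ⇒ 14 ⇒ 8 + 13.** The two CH2OH groups are traced to two ester groups, and the C3–C4 bond is cut. A malonate is the natural prochiral C3 synthon and a benzylic bromide its partner. The gain is a split into a ring B fragment and a ring A fragment. The forward steps must alkylate a hindered tertiary carbanion and reduce two esters while the aryl bromide survives.

**8 ⇒ 6 + 7.** The C3–C1' bond is cut. The forward step is an α-arylation of 7. Because 6 is a bromide, a palladium catalyst with a bulky phosphine is used in place of a copper catalyst, which would call for an iodide.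

**6 ⇒ 4 ⇒ 2 + 3, and 2 ⇒ 1.** Ring D is opened at C3'–C(vinyl) and O2'–CMe2, which leads to an aryl propargyl ether and on to a phenol and 3. The bromine of 1 has two roles: it is the handle for the arylation and it blocks one ortho position, so the Claisen shift can only go to the carbon between the two oxygens. The demand falls on the first step, which must tell the two hydroxyl groups of 1 apart.

**13 ⇒ 12 ⇒ 11 ⇒ 9.** The C4–C4a bond is cut back to a formylation of 9. The symmetry of 9 means only one regiochemical question arises: formylation next to bromine against formylation between the two methoxy groups.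

## Other disconnections considered

**Alternative 1:** The cut runs through C3–C1' and a temporary C4–O2' bond, so the isoflavan is traced to pterocarpan A3 and this to 5,7-dimethoxy-2H-chromene A1 and 2-iodo-5-(methoxymethoxy)phenol A2. In the forward step Pd(OAc)2, Ag2CO3 and a chiral bisphosphine would add the aryl group of A2 to C3 of A1 and close the phenol oxygen onto the benzylic C4, giving cis-fused A3. Benzylic C–O hydrogenolysis, done before any styrenic ring D exists, would open A3 to the 2'-hydroxyisoflavan A4. Ring D would follow by propargylation with 3 and Claisen cyclisation, and the ring A endgame would be that of steps 13 and 14.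
- In its favour: the C3–C1' bond and the stereocentre are made in one convergent step from two small pieces. The 2'-oxygen arrives in the right place and the Claisen shift has only C3' to go to. No carbon is added and removed and no stoichiometric rhodium is needed.
- Against it: the racemic oxyarylation is an established reaction type, but a highly enantioselective version under silver-promoted conditions is not, so the step that carries the stereochemistry would have to be developed. A1 is also a sensitive, easily isomerised partner.
- Comparison: on structure both plans set C3 during a ring closure, and the alternative is the better one in convergence. On mechanism the chosen plan has the closer precedent, because it selects between enantiotopic groups in a known substrate class. On step economy the alternative is better, at about ten steps against fourteen. The ring A endgame and its risks are equal.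

**Alternative 2:** The cut is made at C3–C1' and C4–C4a, with C2 and the O1–C2 bond added afterwards. The aryllithium A7, made from bromide A6, would be added to vinylboronic ester A5. The resulting ate complex would react with aryl triflate A8 under Pd(OAc)2 and a chiral ferrocenyl bisphosphine: ring B shifts from boron to carbon as palladium binds the alkene, and reductive elimination joins C4 to C4a, giving boronate A9. One-carbon homologation of the C–B bond, oxidation, release of the ring A phenol and a Mitsunobu closure would then build ring C.
- In its favour: both aryl groups are joined in one enantioselective step of a well-developed reaction type. The tertiary centre is formed directly, without a surplus carbon, and the C–B bond is a stereospecific handle. On mechanism and on directness of the stereocentre this alternative is the equal or the better of the chosen plan.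
- Against it: A9 lacks C2, so four further operations are needed before ring C exists. A8 is an electron-rich triflate flanked by two ortho oxygen groups, which makes oxidative addition and the following events at palladium demanding. A tetra-oxygenated ring A precursor and a silyl/MOM pair that must be taken apart selectively add work.
- Comparison: on structure the chosen plan closes ring C in the stereo-defining step, whereas here ring C is a separate task. On step economy the two are about equal, at thirteen to fifteen steps.

**Alternative 3:** All four ring B bonds (C1'–C2', C2'–C3', C4'–C5', C5'–C6') are cut, so ring B is built onto a chroman that is already chiral. Irradiation of diazo enone A10 would give a vinylketene by Wolff rearrangement. This would add to siloxyalkyne A11 in a [2+2] step, and four-electron ring opening followed by six-electron electrocyclisation would give phenol A12. Oxidative cyclisation of the ortho-prenylphenol would then make ring D before the ring A endgame.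
- In its favour: the substitution pattern of ring B (free 2'-OH, 3'-prenyl, protected 4'-O) follows from the connectivity of the partners with full regiocontrol. On this point it is better than the chosen plan, which depends on a selective mono-protection in step 1. The key step is neutral and metal-free.
- Against it: the key step does not create the stereocentre. C3 has to be set beforehand in a separate asymmetric synthesis and is then carried at the γ position of an enone, where dienolisation during diazo transfer threatens its configuration. A11 needs several steps, and the oxidative closure of ring D has to be done beside an electron-rich chroman.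
- Comparison: on structure it is the only plan that makes ring B de novo. On mechanism the pericyclic cascade is reliable in general, so the two plans are equal there. On step economy it is the longest, at sixteen or more steps, and it leaves the stereochemical problem unsolved.

Key step: step 10

## Route

**Step 1**
Reactants: 1 4-bromoresorcinol
Product: 2 2-bromo-5-(methoxymethoxy)phenol
Conditions: NaH (2.2 equiv), THF/DMF, 0 °C; MOMCl (1.0 equiv), −40 → 0 °C; aq NH4Cl
Reagents that add atoms: chloromethyl methyl ether (MOMCl), COCCl
Why: Williamson-type O-alkylation of the resorcinol dianion; the phenoxide para to bromine is the more basic and the less hindered one (the other is inductively stabilised and shielded by the ortho bromine), so the single equivalent of MOMCl should be taken up there.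

**Step 2**
Reactants: 2 2-bromo-5-(methoxymethoxy)phenol; 3 3-chloro-3-methylbut-1-yne
Product: 4 1-bromo-4-(methoxymethoxy)-2-[(2-methylbut-3-yn-2-yl)oxy]benzene
Conditions: CuCl2·2H2O (1 mol %), DBU (1.5 equiv), MeCN, 0 °C → rt
Reagents that add atoms: none
Why: Copper-catalysed propargylic substitution of the tertiary chloride by the only remaining phenol, a standard way to aryl 1,1-dimethylpropargyl ethers; acidic ortho-halophenols are good substrates.

**Step 3**
Reactants: 4 1-bromo-4-(methoxymethoxy)-2-[(2-methylbut-3-yn-2-yl)oxy]benzene
Product: 6 8-bromo-5-(methoxymethoxy)-2,2-dimethyl-2H-chromene, via allenylphenol 5 (not isolated)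
Conditions: PhNEt2, 180 °C
Reagents that add atoms: none
Why: Aromatic propargyl Claisen rearrangement; the [3,3] shift can only reach the ortho carbon between the two oxygens because the other ortho position carries bromine, and the allenylphenol then closes ring D by 1,5-hydrogen shift and oxa-6π electrocyclisation; the basic solvent protects the MOM acetal.

**Step 4**
Reactants: 6 8-bromo-5-(methoxymethoxy)-2,2-dimethyl-2H-chromene; 7 diethyl malonate
Product: 8 diethyl 2-[5-(methoxymethoxy)-2,2-dimethyl-2H-chromen-8-yl]propanedioate
Conditions: Pd(OAc)2 (2 mol %), P(t-Bu)3·HBF4 (4 mol %), K3PO4 (3 equiv), toluene, 80 °C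
Reagents that add atoms: none
Why: Palladium-catalysed α-arylation of a malonate (oxidative addition of C–Br to zerovalent palladium, enolate binding, reductive elimination), which accepts electron-rich ortho-alkoxy aryl bromides; the product stays as its unreactive enolate, so a second arylation is not expected.

**Step 5**
Reactants: 9 1-bromo-3,5-dimethoxybenzene
Product: 11 2-bromo-4,6-dimethoxybenzaldehyde, via aryl iminium chloride 10 (not isolated)
Conditions: POCl3 (1.5 equiv), DMF, 0 → 90 °C; then aq NaOAc
Reagents that add atoms: N,N-dimethylformamide, CN(C)C=O; water, O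
Why: Vilsmeier–Haack formylation; attack next to bromine (ortho and para to the two methoxy groups) should be preferred over the crowded carbon between the two methoxy groups, and any minor isomer is removed by crystallisation.

**Step 6**
Reactants: 11 2-bromo-4,6-dimethoxybenzaldehyde
Product: 12 (2-bromo-4,6-dimethoxyphenyl)methanol
Conditions: NaBH4, MeOH/THF, 0 °C
Reagents that add atoms: none
Why: Borohydride reduction of an aryl aldehyde; the aryl bromide is untouched.

**Step 7**
Reactants: 12 (2-bromo-4,6-dimethoxyphenyl)methanol
Product: 13 1-bromo-2-(bromomethyl)-3,5-dimethoxybenzene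
Conditions: PBr3 (0.4 equiv), CH2Cl2, 0 °C; used at once without purification
Reagents that add atoms: phosphorus tribromide, BrP(Br)Br
Why: Conversion of a benzylic alcohol into the bromide through its phosphite ester; the electron-rich bromide is labile, so it is taken straight into step 8.

**Step 8**
Reactants: 8 diethyl 2-[5-(methoxymethoxy)-2,2-dimethyl-2H-chromen-8-yl]propanedioate; 13 1-bromo-2-(bromomethyl)-3,5-dimethoxybenzene
Product: 14 diethyl 2-[(2-bromo-4,6-dimethoxyphenyl)methyl]-2-[5-(methoxymethoxy)-2,2-dimethyl-2H-chromen-8-yl]propanedioate
Conditions: NaH (1.1 equiv), DMF, 0 °C; then 13, 0 °C → rt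
Reagents that add atoms: none
Why: SN2 C-alkylation of the arylmalonate sodium enolate by an activated benzylic bromide (malonic ester alkylation); the new quaternary carbon is the future C3 and is achiral because it carries two identical ester groups.

**Step 9**
Reactants: 14 diethyl 2-[(2-bromo-4,6-dimethoxyphenyl)methyl]-2-[5-(methoxymethoxy)-2,2-dimethyl-2H-chromen-8-yl]propanedioate
Product: 15 2-[(2-bromo-4,6-dimethoxyphenyl)methyl]-2-[5-(methoxymethoxy)-2,2-dimethyl-2H-chromen-8-yl]propane-1,3-diol
Conditions: LiAlH4 (2.5 equiv), THF, 0 °C → rt; then H2O, aq NaOH
Reagents that add atoms: none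
Why: Hydride reduction of both esters to the prochiral 1,3-diol; aryl bromide, MOM acetal and the ring D alkene are inert to LiAlH4 at or below room temperature, and the low temperature holds back retro-aldol loss of formaldehyde.

**Step 10**
Reactants: 15 2-[(2-bromo-4,6-dimethoxyphenyl)methyl]-2-[5-(methoxymethoxy)-2,2-dimethyl-2H-chromen-8-yl]propane-1,3-diol
Product: 16 [(3R)-5,7-dimethoxy-3-[5-(methoxymethoxy)-2,2-dimethyl-2H-chromen-8-yl]-3,4-dihydro-2H-chromen-3-yl]methanol
Conditions: CuI (10 mol %), (1R,2R)- or (1S,2S)-N,N'-dimethyl-1,2-diphenylethane-1,2-diamine (20 mol %), Cs2CO3 (2 equiv), MeCN, 0.05 M, 40–50 °C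
Reagents that add atoms: none
Why: Cs2CO3 turns one hydroxymethyl group into an alkoxide on the diamine-bound monovalent copper; the tethered C8a–Br bond then adds to the metal to give a trivalent aryl copper alkoxide, and C–O reductive elimination forms O1–C8a and returns monovalent copper. The closest known reaction type is the copper/chiral-diamine Ullmann-type desymmetrising O-arylation of 2-substituted 2-(2-halobenzyl)propane-1,3-diols, which gives chroman-3-ylmethanols with a quaternary C3. Ring C closes as a six-membered ring by 6-exo attack of oxygen on the aromatic carbon that carries the leaving bromide. C3 becomes stereogenic in this ring closure: the chiral diamine on copper decides which of the two enantiotopic alkoxides is carried through the cyclic transition state, in which ring B and the spectator CH2OH must take pseudo-equatorial and pseudo-axial places of very different size. The step needs enantiotopic-group selectivity only; site selectivity is fixed because 15 has a single C–Br bond and no free phenol, and dilution keeps intermolecular O-arylation down. The substrate helps in that both methoxy groups are meta to C8a and do not deactivate the C–Br bond, C8 is unsubstituted, and the MOM ether and ring D are inert to carbonate. The ligand antipode that leads to (R)-16 is used.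

**Step 11**
Reactants: 16 [(3R)-5,7-dimethoxy-3-[5-(methoxymethoxy)-2,2-dimethyl-2H-chromen-8-yl]-3,4-dihydro-2H-chromen-3-yl]methanol
Product: 17 (3S)-5,7-dimethoxy-3-[5-(methoxymethoxy)-2,2-dimethyl-2H-chromen-8-yl]-3,4-dihydro-2H-chromene-3-carbaldehyde
Conditions: Dess–Martin periodinane (1.3 equiv), CH2Cl2, rt
Reagents that add atoms: none
Why: Dess–Martin oxidation of a neopentyl primary alcohol under near-neutral conditions that spare ring D and the MOM ether; the aldehyde has no α-hydrogen, so C3 cannot epimerise, and the descriptor changes to S only because CHO outranks C2.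

**Step 12**
Reactants: 17 (3S)-5,7-dimethoxy-3-[5-(methoxymethoxy)-2,2-dimethyl-2H-chromen-8-yl]-3,4-dihydro-2H-chromene-3-carbaldehyde
Product: 18 (3R)-5,7-dimethoxy-3-[5-(methoxymethoxy)-2,2-dimethyl-2H-chromen-8-yl]-3,4-dihydro-2H-chromene
Conditions: RhCl(PPh3)3 (1.1 equiv), PhCN, 130 °C
Reagents that add atoms: none
Why: Tsuji–Wilkinson decarbonylation: the formyl C–H bond adds to monovalent rhodium, CO is extruded by migration of the alkyl group to the metal and C–H reductive elimination follows, both with retention, so hydrogen takes the place of CHO and C3 becomes the (3R) tertiary centre; the reaction type is established for α-aryl α,α-dialkyl aldehydes.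

**Step 13**
Reactants: 18 (3R)-5,7-dimethoxy-3-[5-(methoxymethoxy)-2,2-dimethyl-2H-chromen-8-yl]-3,4-dihydro-2H-chromene
Product: 20 (3R)-5,7-dimethoxy-3-[5-(methoxymethoxy)-2,2-dimethyl-2H-chromen-8-yl]-3,4-dihydro-2H-chromene-8-carbaldehyde, via C8 iminium chloride 19 (not isolated)
Conditions: POCl3 (1.3 equiv), DMF, 0 °C → rt; then aq NaOAc
Reagents that add atoms: N,N-dimethylformamide, CN(C)C=O; water, O
Why: Vilsmeier–Haack formylation; ring A with three oxygen donors should react well before ring B with two, and C8, flanked by one methoxy group and the tied-back ring oxygen, is less crowded than C6 between two methoxy groups; buffered hydrolysis protects the MOM acetal and ring D.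

**Step 14**
Reactants: 20 (3R)-5,7-dimethoxy-3-[5-(methoxymethoxy)-2,2-dimethyl-2H-chromen-8-yl]-3,4-dihydro-2H-chromene-8-carbaldehyde
Product: 22 (3R)-7-hydroxy-3-(5-hydroxy-2,2-dimethyl-2H-chromen-8-yl)-5-methoxy-3,4-dihydro-2H-chromene-8-carbaldehyde, via MOM-free dimethyl ether 21 (not isolated)
Conditions: BCl3 (4 equiv), CH2Cl2, −78 → 0 °C; then H2O
Reagents that add atoms: none
Why: BCl3 first cleaves the MOM acetal, then performs the chelation-controlled O-demethylation: boron bridges the C8 carbonyl oxygen and O7 and chloride removes that methyl group, while the unchelated 5-OMe stays and the other ortho ether (O1–C2) is protected by the slower SN2 at a branched ring carbon; low temperature limits ionisation of ring D.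

## Compound list

1 | 4-bromoresorcinol | Oc1ccc(Br)c(O)c1 | starting material
2 | 2-bromo-5-(methoxymethoxy)phenol | COCOc1ccc(Br)c(O)c1 | intermediate
3 | 3-chloro-3-methylbut-1-yne | CC(C)(Cl)C#C | starting material
4 | 1-bromo-4-(methoxymethoxy)-2-[(2-methylbut-3-yn-2-yl)oxy]benzene | COCOc1ccc(Br)c(OC(C)(C)C#C)c1 | intermediate
5 | 6-bromo-3-(methoxymethoxy)-2-(3-methylbuta-1,2-dien-1-yl)phenol | COCOc1ccc(Br)c(O)c1C=C=C(C)C | intermediate (not isolated)
6 | 8-bromo-5-(methoxymethoxy)-2,2-dimethyl-2H-chromene | CC1(C)C=Cc2c(OCOC)ccc(Br)c2O1 | intermediate
7 | diethyl malonate | CCOC(=O)CC(=O)OCC | starting material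
8 | diethyl 2-[5-(methoxymethoxy)-2,2-dimethyl-2H-chromen-8-yl]propanedioate | CCOC(=O)C(C(=O)OCC)c1ccc(OCOC)c2c1OC(C)(C)C=C2 | intermediate
9 | 1-bromo-3,5-dimethoxybenzene | COc1cc(Br)cc(OC)c1 | starting material
10 | [(2-bromo-4,6-dimethoxyphenyl)methylidene]dimethylammonium chloride | COc1cc(OC)c(C=[N+](C)C)c(Br)c1.[Cl-] | intermediate (not isolated)
11 | 2-bromo-4,6-dimethoxybenzaldehyde | COc1cc(OC)c(C=O)c(Br)c1 | intermediate
12 | (2-bromo-4,6-dimethoxyphenyl)methanol | COc1cc(OC)c(CO)c(Br)c1 | intermediate
13 | 1-bromo-2-(bromomethyl)-3,5-dimethoxybenzene | COc1cc(OC)c(CBr)c(Br)c1 | intermediate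
14 | diethyl 2-[(2-bromo-4,6-dimethoxyphenyl)methyl]-2-[5-(methoxymethoxy)-2,2-dimethyl-2H-chromen-8-yl]propanedioate | CCOC(=O)C(Cc1c(Br)cc(OC)cc1OC)(C(=O)OCC)c1ccc(OCOC)c2c1OC(C)(C)C=C2 | intermediate
15 | 2-[(2-bromo-4,6-dimethoxyphenyl)methyl]-2-[5-(methoxymethoxy)-2,2-dimethyl-2H-chromen-8-yl]propane-1,3-diol | COc1cc(OC)cc(Br)c1CC(CO)(CO)c1ccc(OCOC)c2c1OC(C)(C)C=C2 | intermediate
16 | [(3R)-5,7-dimethoxy-3-[5-(methoxymethoxy)-2,2-dimethyl-2H-chromen-8-yl]-3,4-dihydro-2H-chromen-3-yl]methanol | COc1cc(OC)cc2c1C[C@](CO)(c1ccc(OCOC)c3c1OC(C)(C)C=C3)CO2 | intermediate
17 | (3S)-5,7-dimethoxy-3-[5-(methoxymethoxy)-2,2-dimethyl-2H-chromen-8-yl]-3,4-dihydro-2H-chromene-3-carbaldehyde | COc1cc(OC)cc2c1C[C@](C=O)(c1ccc(OCOC)c3c1OC(C)(C)C=C3)CO2 | intermediate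
18 | (3R)-5,7-dimethoxy-3-[5-(methoxymethoxy)-2,2-dimethyl-2H-chromen-8-yl]-3,4-dihydro-2H-chromene | COc1cc(OC)cc2c1C[C@H](c1ccc(OCOC)c3c1OC(C)(C)C=C3)CO2 | intermediate
19 | [[(3R)-5,7-dimethoxy-3-[5-(methoxymethoxy)-2,2-dimethyl-2H-chromen-8-yl]-3,4-dihydro-2H-chromen-8-yl]methylidene]dimethylammonium chloride | COc1cc(OC)c(C=[N+](C)C)c2c1C[C@H](c1ccc(OCOC)c3c1OC(C)(C)C=C3)CO2.[Cl-] | intermediate (not isolated)
20 | (3R)-5,7-dimethoxy-3-[5-(methoxymethoxy)-2,2-dimethyl-2H-chromen-8-yl]-3,4-dihydro-2H-chromene-8-carbaldehyde | COc1cc(OC)c(C=O)c2c1C[C@H](c1ccc(OCOC)c3c1OC(C)(C)C=C3)CO2 | intermediate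
21 | (3R)-3-(5-hydroxy-2,2-dimethyl-2H-chromen-8-yl)-5,7-dimethoxy-3,4-dihydro-2H-chromene-8-carbaldehyde | COc1cc(OC)c(C=O)c2c1C[C@H](c1ccc(O)c3c1OC(C)(C)C=C3)CO2 | intermediate (not isolated)
22 | (3R)-7-hydroxy-3-(5-hydroxy-2,2-dimethyl-2H-chromen-8-yl)-5-methoxy-3,4-dihydro-2H-chromene-8-carbaldehyde | COc1cc(O)c(C=O)c2c1C[C@H](c1ccc(O)c3c1OC(C)(C)C=C3)CO2 | target

## Step count and uncertain steps

Total step count: 14. Longest linear sequence: 11 (steps 1–4 and 8–14); the ring A branch (steps 5–7) joins at step 8.

**Step 10 (key step).** The likely failure is poor discrimination between the two enantiotopic hydroxymethyl groups. A related one is slow oxidative addition of the aryl bromide at the mild temperature that good selectivity needs, so that heating erodes the enantiomeric purity. The fallback gives up catalytic desymmetrisation in favour of resolution. It sets out from 15, which is closed without a chiral ligand (CuI, 1,10-phenanthroline, Cs2CO3, toluene, 110 °C) to the racemic alcohol rac-[5,7-dimethoxy-3-[5-(methoxymethoxy)-2,2-dimethyl-2H-chromen-8-yl]-3,4-dihydro-2H-chromen-3-yl]methanol F1. Preparative chromatography on a chiral stationary phase then separates the wanted enantiomer from the (3S)-alcohol F2, which is discarded. The route is rejoined at 16.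

**Step 12.** The tertiary alkylrhodium hydride may undergo β-hydride elimination to isoflavenes in place of C–H reductive elimination. CO extrusion at the congested benzylic carbon may also be so slow that thermal loss of the MOM group sets in. The fallback changes the substrate and the metal: it sets out from 16 and removes the hydroxymethyl group in one operation by iridium-catalysed acceptorless dehydrogenative decarbonylation ([Ir(coe)2Cl]2, rac-BINAP, LiCl, mesitylene, reflux). The aldehyde then never accumulates, and the route is rejoined at 18. This detour makes no compound outside the list (F0).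

**Step 13.** Site selectivity may be poor, with attack at C6 or on ring B competing with C8, and the MOM acetal may be lost during hydrolysis of the iminium salt. The fallback replaces direct formylation by halogenation and metalation. From 18, NBS (1.0 equiv, CH2Cl2, −78 °C) should brominate C8, the position for which halogenation of 5,7-dialkoxychromans shows the clearest preference, to give (3R)-8-bromo-5,7-dimethoxy-3-[5-(methoxymethoxy)-2,2-dimethyl-2H-chromen-8-yl]-3,4-dihydro-2H-chromene F3. Bromine–lithium exchange (n-BuLi, THF, −78 °C) and quenching with DMF then place the formyl group regiospecifically, and the route is rejoined at 20.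

**Step 14.** Ring D may be opened by Lewis-acid ionisation of its tertiary allylic aryl ether, the O1–C2 bond may be cleaved in competition with the chelated methyl ether, and the liberated chloromethyl ether may alkylate a ring. The fallback splits the step into two milder, boron-free operations. From 20, a catalytic amount of HCl in MeOH at 40 °C removes the MOM group, and 21 is now isolated. MgI2·OEt2 in toluene/Et2O at 60–80 °C then cleaves only the methoxy group held next to the formyl group, and the route is rejoined at 22. No compound outside the list is made (F0).

**Step 1.** The two phenoxides may not be differentiated well enough, which would give the regioisomeric ether and the bis-ether. The fallback uses steric control. From 1, TBDPSCl and imidazole (CH2Cl2, 0 °C) should silylate the unhindered hydroxyl to 2-bromo-5-[tert-butyl(diphenyl)silyl]oxyphenol F4. Propargylation with 3 under the conditions of step 2 gives the silyl propargyl ether F5, and heating as in step 3 gives the silyl chromene F6. TBAF (THF, 0 °C) frees 8-bromo-2,2-dimethyl-2H-chromen-5-ol F7, and NaH/MOMCl rejoins the route at 6.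

## Further compounds

F1 | step 10 | rac-[5,7-dimethoxy-3-[5-(methoxymethoxy)-2,2-dimethyl-2H-chromen-8-yl]-3,4-dihydro-2H-chromen-3-yl]methanol | COc1cc(OC)cc2c1CC(CO)(c1ccc(OCOC)c3c1OC(C)(C)C=C3)CO2
F2 | step 10 | [(3S)-5,7-dimethoxy-3-[5-(methoxymethoxy)-2,2-dimethyl-2H-chromen-8-yl]-3,4-dihydro-2H-chromen-3-yl]methanol | COc1cc(OC)cc2c1C[C@@](CO)(c1ccc(OCOC)c3c1OC(C)(C)C=C3)CO2
F0 | step 12 | none | none
F3 | step 13 | (3R)-8-bromo-5,7-dimethoxy-3-[5-(methoxymethoxy)-2,2-dimethyl-2H-chromen-8-yl]-3,4-dihydro-2H-chromene | COc1cc(OC)c(Br)c2c1C[C@H](c1ccc(OCOC)c3c1OC(C)(C)C=C3)CO2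
F0 | step 14 | none | none
F4 | step 1 | 2-bromo-5-[tert-butyl(diphenyl)silyl]oxyphenol | CC(C)(C)[Si](Oc1ccc(Br)c(O)c1)(c1ccccc1)c1ccccc1
F5 | step 1 | [4-bromo-3-[(2-methylbut-3-yn-2-yl)oxy]phenoxy](tert-butyl)diphenylsilane | CC(C)(C)[Si](Oc1ccc(Br)c(OC(C)(C)C#C)c1)(c1ccccc1)c1ccccc1
F6 | step 1 | [(8-bromo-2,2-dimethyl-2H-chromen-5-yl)oxy](tert-butyl)diphenylsilane | CC1(C)C=Cc2c(O[Si](c3ccccc3)(c3ccccc3)C(C)(C)C)ccc(Br)c2O1
F7 | step 1 | 8-bromo-2,2-dimethyl-2H-chromen-5-ol | CC1(C)C=Cc2c(O)ccc(Br)c2O1
A1 | alternative 1 | 5,7-dimethoxy-2H-chromene | COc1cc(OC)c2C=CCOc2c1
A2 | alternative 1 | 2-iodo-5-(methoxymethoxy)phenol | COCOc1ccc(I)c(O)c1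
A3 | alternative 1 | (6aR,11aR)-1,3-dimethoxy-9-(methoxymethoxy)pterocarpan | COc1cc(OC)cc2c1[C@@H]1Oc3cc(OCOC)ccc3[C@@H]1CO2
A4 | alternative 1 | 2-[(3R)-5,7-dimethoxy-3,4-dihydro-2H-chromen-3-yl]-5-(methoxymethoxy)phenol | COc1cc(OC)cc2c1C[C@H](c1ccc(OCOC)cc1O)CO2
A5 | alternative 2 | 2-ethenyl-4,4,5,5-tetramethyl-1,3,2-dioxaborolane | C=CB1OC(C)(C)C(C)(C)O1
A6 | alternative 2 | 8-bromo-2,2-dimethyl-5-(triisopropylsilyloxy)-2H-chromene | CC1(C)C=Cc2c(O[Si](C(C)C)(C(C)C)C(C)C)ccc(Br)c2O1
A7 | alternative 2 | [2,2-dimethyl-5-(triisopropylsilyloxy)-2H-chromen-8-yl]lithium | CC1(C)C=Cc2c(O[Si](C(C)C)(C(C)C)C(C)C)ccc([Li])c2O1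
A8 | alternative 2 | 2,4-dimethoxy-6-(methoxymethoxy)phenyl trifluoromethanesulfonate | COCOc1cc(OC)cc(OC)c1OS(=O)(=O)C(F)(F)F
A9 | alternative 2 | 2-[(1R)-2-[2,4-dimethoxy-6-(methoxymethoxy)phenyl]-1-[2,2-dimethyl-5-(triisopropylsilyloxy)-2H-chromen-8-yl]ethyl]-4,4,5,5-tetramethyl-1,3,2-dioxaborolane | COc1cc(OC)cc(OCOC)c1C[C@H](c1ccc(O[Si](C(C)C)(C(C)C)C(C)C)c2c1OC(C)(C)C=C2)B1OC(C)(C)C(C)(C)O1
A10 | alternative 3 | (3E)-1-diazo-4-[(3R)-5,7-dimethoxy-3,4-dihydro-2H-chromen-3-yl]but-3-en-2-one | COc1cc(OC)cc2c1C[C@H](/C=C/C(=O)C=[N+]=[N-])CO2
A11 | alternative 3 | 5-methyl-1-(triisopropylsilyloxy)hex-4-en-1-yne | CC(C)=CCC#CO[Si](C(C)C)(C(C)C)C(C)C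
A12 | alternative 3 | (3R)-2'-hydroxy-5,7-dimethoxy-3'-prenyl-4'-(triisopropylsilyloxy)isoflavan | COc1cc(OC)cc2c1C[C@H](c1ccc(O[Si](C(C)C)(C(C)C)C(C)C)c(CC=C(C)C)c1O)CO2
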